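In the oxolan-2-one ring the ring oxygen O1 sits on the quaternary carbon C5 anti to the hydroxyl on the neighbouring exocyclic carbon C1', and the carbonyl carbon C2 is three bonds from C5. That pattern is what a trans-γ,δ-epoxy acid leaves behind when it lactonises, so the route is built on the O1–C5 disconnection. In a single operation the carboxyl oxygen displaces the epoxide oxygen at the tertiary carbon with inversion: the γ-lactone closes and the displaced oxygen becomes the C1' hydroxyl. The precursor is (4R,5R)-4,5-epoxy-4-methyl-8-oxononanoic acid, made by Shi epoxidation of an (E)-alkene from a Johnson–Claisen rearrangement; its methyl ketone later takes on the furyl dienyl chain.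

Key step: step 6

Remark: primed locants C1'–C11' count the side chain outward from the carbinol carbon on C5; in step 14 the ligand antipode is taken to be the one that delivers the alkenyl group to the Re face of the ketone, an assignment to be confirmed on a simple methyl ketone before material is committed.

Step 1
Reactants: 1 pent-4-enal; 2 isopropenylmagnesium bromide, CH2=C(CH3)MgBr
Product: 3 (±)-2-methylhepta-1,6-dien-3-ol
Conditions: THF, −78 → 0 °C; aqueous work-up
Reagents that add atoms: none
Why: 1,2-addition of a vinylic Grignard reagent to an unhindered aldehyde is fast at low temperature; the new carbinol centre is racemic, which is harmless because step 2 erases it.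

Step 2
Reactants: 3; 4 triethyl orthoacetate
Product: 6 ethyl (4E)-4-methylnona-4,8-dienoate, via ketene acetal 5 (not isolated)
Conditions: 4 (6 equiv, neat), EtCO2H (5 mol%), 140 °C, EtOH distilled off
Reagents that add atoms: none
Why: Johnson–Claisen (orthoester Claisen) rearrangement: ketene acetal 5 rearranges through a chair in which the butenyl group is equatorial (the axial alternative clashes with the 2-methyl group), so the trisubstituted alkene should form as the (E)-isomer and no stereocentre remains.

Step 3
Reactants: 6
Product: 7 ethyl (4E)-4-methyl-8-oxonon-4-enoate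
Conditions: PdCl2 (10 mol%), CuCl (1 equiv), O2 (1 atm), DMF/H2O 7:1, rt
Reagents that add atoms: water, O
Why: Tsuji–Wacker oxidation: divalent palladium hydroxypalladates the monosubstituted alkene far faster than the trisubstituted one and adds water in the Markovnikov sense, so only the chain end should become the methyl ketone.

Step 4
Reactants: 7
Product: 8 ethyl (4R,5R)-4,5-epoxy-4-methyl-8-oxononanoate
Conditions: D-fructose-derived Shi ketone (1,2:4,5-di-O-isopropylidene-β-D-erythro-2,3-hexodiulo-2,6-pyranose, 30 mol%), KHSO5 (Oxone, 2KHSO5·KHSO4·K2SO4), K2CO3, Bu4NHSO4 (5 mol%), MeCN/CH2(OMe)2, aq. Na2B4O7–Na2H2(EDTA), pH 10.5, 0 °C; filtration through Et3N-deactivated silica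
Reagents that add atoms: potassium peroxymonosulfate (KHSO5), [K+].[O-]S(=O)(=O)OO
Why: Shi asymmetric epoxidation: the dioxirane of the fructose-derived ketone transfers oxygen through a spiro transition state that, for (E)-trisubstituted alkenes, attacks the face giving the (4R,5R)-trans-epoxide, so both stereocentres are set by the catalyst, and the buffered basic medium spares the ester, the ketone and the acid-labile epoxy ketone.

Step 5
Reactants: 8
Product: 10 (4R,5R)-4,5-epoxy-4-methyl-8-oxononanoic acid, via lithium carboxylate 9 (not isolated)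
Conditions: LiOH·H2O (1.5 equiv), THF/H2O 3:1, 0 °C; Et2O wash of the basic phase; 0.5 M HCl to pH 5 at 0 °C, EtOAc extraction, concentrated cold and used at once
Reagents that add atoms: lithium hydroxide (LiOH), [Li+].[OH-]
Why: Ester saponification at 0 °C leaves the epoxide alone, since neither hydroxide nor carboxylate opens a trisubstituted epoxide without acid activation; acidifying only to pH 5 in the cold frees the acid, which is carried on immediately because it lactonises on standing.

Step 6
Reactants: 10
Product: 11 (5S)-5-[(1R)-1-hydroxy-4-oxopentyl]-5-methyloxolan-2-one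
Conditions: CSA (5 mol%), CH2Cl2, −20 → 0 °C; Et3N quench
Reagents that add atoms: none
Why: Protonation of the epoxide oxygen polarises the C–O bond at the tertiary carbon C4, the carbonyl oxygen of the tethered carboxyl group attacks C4 from the face opposite the departing oxygen, and loss of a proton from the acyloxonium ion gives the lactone. The closest known reaction type is the acid-promoted lactonisation of γ,δ-epoxy acids prepared by Shi epoxidation. The single ring closes in the 5-exo-tet mode. The new lactone stereocentre C5 (S) is fixed by stereospecific inversion at the (4R)-epoxide carbon, while the carbinol carbon keeps its C–O bond and stays (R), so the trans-epoxide maps onto the anti hydroxy lactone. The step needs attack at the tertiary and not the secondary epoxide carbon, and by the carboxyl and not the C8 ketone oxygen: Markovnikov polarisation together with the five-membered exo transition state secures the first. The second should follow because the ketone oxygen reaches the tertiary carbon only through a six-membered endo transition state and the secondary carbon only by a poorly assisted SN2 attack, both slower than acid closure at low temperature with catalytic acid.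

Step 7
Reactants: 11
Product: 12 (5S)-5-methyl-5-[(1R)-4-oxo-1-(triethylsilyloxy)pentyl]oxolan-2-one
Conditions: TESCl (1.3 equiv), imidazole (2.5 equiv), DMAP (5 mol%), DMF, 0 °C → rt
Reagents that add atoms: chlorotriethylsilane (TESCl), CC[Si](Cl)(CC)CC
Why: Silyl ether formation at the secondary alcohol traps the open-chain hydroxy ketone (not its hemiketal) and removes the only acidic O–H before the organozinc step; no stereocentre is touched.

Step 8
Reactants: 13 furan-3-ylmethanol
Product: 14 3-(chloromethyl)furan
Conditions: SOCl2 (1.1 equiv), pyridine (1.2 equiv), Et2O, 0 °C; kept cold in solution and used promptly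
Reagents that add atoms: thionyl chloride, O=S(Cl)Cl
Why: Chlorodehydroxylation of a primary furylmethyl alcohol with SOCl2/pyridine proceeds by SN2 collapse of the chlorosulfite, and the pyridine buffer protects the acid-sensitive furan.

Step 9
Reactants: 14; 15 prenyl bromide (1-bromo-3-methylbut-2-ene)
Product: 17 perillene [3-(4-methylpent-3-en-1-yl)furan], via (furan-3-ylmethyl)magnesium chloride 16 (not isolated)
Conditions: Mg turnings (2 equiv), THF, 0 °C → rt; then 15, Li2CuCl4 (3 mol%), THF, −10 °C → rt
Reagents that add atoms: none
Why: Li2CuCl4-catalysed cross-coupling of a Grignard reagent with an allylic bromide should occur at the unsubstituted α-carbon of the prenyl unit (the γ-carbon would become quaternary), and copper catalysis keeps the furylmethyl nucleophile from reacting through the ring.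

Step 10
Reactants: 17
Product: 19 (2E)-5-(furan-3-yl)-2-methylpent-2-en-1-ol, via (2E)-5-(furan-3-yl)-2-methylpent-2-enal 18 (not isolated)
Conditions: SeO2 (0.5 equiv), t-BuOOH (3 equiv), salicylic acid (10 mol%), CH2Cl2, 0 °C → rt; then NaBH4, MeOH, 0 °C
Reagents that add atoms: selenium dioxide (SeO2), O=[Se]=O; tert-butyl hydroperoxide, CC(C)(C)OO
Why: Riley allylic oxidation (ene reaction, then [2,3]-sigmatropic shift) selectively hydroxylates the (E)-methyl group of a gem-dimethyl trisubstituted alkene, which fixes the (E) geometry, and borohydride returns any over-oxidised enal 18 to the alcohol.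

Step 11
Reactants: 19
Product: 20 3-[(3E)-5-bromo-4-methylpent-3-en-1-yl]furan
Conditions: CBr4 (1.2 equiv), PPh3 (1.25 equiv), CH2Cl2, 0 °C; used without storage
Reagents that add atoms: tetrabromomethane, BrC(Br)(Br)Br
Why: Appel bromination converts the primary allylic alcohol into the bromide by SN2 displacement of the oxyphosphonium group under neutral conditions, so neither allylic transposition, alkene isomerisation nor acid damage to the furan is expected.

Step 12
Reactants: 20; 21 ethynyltrimethylsilane
Product: 23 [(4E)-7-(furan-3-yl)-4-methylhept-4-en-1-yn-1-yl]trimethylsilane, via [(trimethylsilyl)ethynyl]magnesium bromide 22 (not isolated)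
Conditions: 21 (1.5 equiv), EtMgBr (1.4 equiv), THF, 0 °C → rt; CuBr·SMe2 (10 mol%), then 20, THF, 0 → 50 °C
Reagents that add atoms: none
Why: Copper-catalysed coupling of an alkynyl Grignard reagent with a primary allylic bromide should give the skipped enyne by substitution at the primary carbon with the (E)-alkene retained, and the silyl cap prevents double allylation of the alkyne.

Step 13
Reactants: 23
Product: 24 3-[(3E)-4-methylhept-3-en-6-yn-1-yl]furan
Conditions: K2CO3 (0.5 equiv), MeOH, rt
Reagents that add atoms: none
Why: Protodesilylation of the alkynylsilane by methanolysis is mild enough that the skipped enyne should not isomerise to an allene or a conjugated enyne.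

Step 14
Reactants: 12; 24
Product: 27 (5S)-5-[(1R,4S,5E,8E)-11-(furan-3-yl)-4-hydroxy-4,8-dimethyl-1-(triethylsilyloxy)undeca-5,8-dien-1-yl]-5-methyloxolan-2-one, via alkenylzirconocene chloride 25 (not isolated), via alkenyl(methyl)zinc 26 (not isolated)
Conditions: 24 (1.6 equiv), Cp2Zr(H)Cl (1.5 equiv), CH2Cl2, rt; solvent switch to toluene; ZnMe2 (1.5 equiv), −78 °C; bis(sulfonamide) diol ligand from trans-cyclohexane-1,2-diamine and camphor-10-sulfonyl chloride (Re-face antipode, 10 mol%), Ti(OiPr)4 (1.2 equiv), then 12, toluene, 0 °C → rt
Reagents that add atoms: none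
Why: Syn, anti-Markovnikov hydrozirconation of the terminal alkyne gives the (E)-alkenylzirconium, zirconium-to-zinc transmetalation and titanium/bis(sulfonamide) diol-catalysed asymmetric alkenylation of the ketone then form the tertiary allylic alcohol, the chiral ligand directing the alkenyl group to the Re face to set (4'S), while the organozinc leaves lactone, silyl ether and furan alone.

Step 15
Reactants: 27
Product: 28 (5S)-5-[(1R,4S,5E,8E)-11-(furan-3-yl)-1,4-dihydroxy-4,8-dimethylundeca-5,8-dien-1-yl]-5-methyloxolan-2-one (target)
Conditions: HF·pyridine, excess pyridine, THF, 0 °C → rt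
Reagents that add atoms: none
Why: Fluoride cleavage of the triethylsilyl ether under pyridine-buffered conditions is neither acidic enough to ionise the tertiary allylic alcohol or open the furan nor basic enough to translactonise, so the three stereocentres and both alkenes should be untouched.

Compound list
1 | pent-4-enal | C=CCCC=O | starting material
2 | isopropenylmagnesium bromide | CC(=C)[Mg]Br | starting material
3 | (±)-2-methylhepta-1,6-dien-3-ol | CC(=C)C(O)CCC=C | intermediate
4 | triethyl orthoacetate (1,1,1-triethoxyethane) | CC(OCC)(OCC)OCC | starting material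
5 | (±)-3-[(1-ethoxyethenyl)oxy]-2-methylhepta-1,6-diene (ketene acetal) | C=C(OCC)OC(CCC=C)C(C)=C | intermediate
6 | ethyl (4E)-4-methylnona-4,8-dienoate | CCOC(=O)CC/C(C)=C/CCC=C | intermediate
7 | ethyl (4E)-4-methyl-8-oxonon-4-enoate | CCOC(=O)CC/C(C)=C/CCC(C)=O | intermediate
8 | ethyl (4R,5R)-4,5-epoxy-4-methyl-8-oxononanoate | CC(=O)CC[C@H]1O[C@]1(C)CCC(=O)OCC | intermediate
9 | lithium (4R,5R)-4,5-epoxy-4-methyl-8-oxononanoate | [Li+].CC(=O)CC[C@H]1O[C@]1(C)CCC(=O)[O-] | intermediate
10 | (4R,5R)-4,5-epoxy-4-methyl-8-oxononanoic acid | CC(=O)CC[C@H]1O[C@]1(C)CCC(=O)O | intermediate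
11 | (5S)-5-[(1R)-1-hydroxy-4-oxopentyl]-5-methyloxolan-2-one | CC(=O)CC[C@@H](O)[C@]1(C)CCC(=O)O1 | intermediate
12 | (5S)-5-methyl-5-[(1R)-4-oxo-1-(triethylsilyloxy)pentyl]oxolan-2-one | CC(=O)CC[C@@H](O[Si](CC)(CC)CC)[C@]1(C)CCC(=O)O1 | intermediate
13 | furan-3-ylmethanol | OCc1ccoc1 | starting material
14 | 3-(chloromethyl)furan | ClCc1ccoc1 | intermediate
15 | prenyl bromide (1-bromo-3-methylbut-2-ene) | CC(C)=CCBr | starting material
16 | (furan-3-ylmethyl)magnesium chloride | Cl[Mg]Cc1ccoc1 | intermediate
17 | perillene, 3-(4-methylpent-3-en-1-yl)furan | CC(C)=CCCc1ccoc1 | intermediate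
18 | (2E)-5-(furan-3-yl)-2-methylpent-2-enal | C/C(=C\CCc1ccoc1)C=O | intermediate
19 | (2E)-5-(furan-3-yl)-2-methylpent-2-en-1-ol | C/C(=C\CCc1ccoc1)CO | intermediate
20 | 3-[(3E)-5-bromo-4-methylpent-3-en-1-yl]furan | C/C(=C\CCc1ccoc1)CBr | intermediate
21 | ethynyltrimethylsilane | C#C[Si](C)(C)C | starting material
22 | [(trimethylsilyl)ethynyl]magnesium bromide | C[Si](C)(C)C#C[Mg]Br | intermediate
23 | [(4E)-7-(furan-3-yl)-4-methylhept-4-en-1-yn-1-yl]trimethylsilane | C/C(=C\CCc1ccoc1)CC#C[Si](C)(C)C | intermediate
24 | 3-[(3E)-4-methylhept-3-en-6-yn-1-yl]furan | C/C(=C\CCc1ccoc1)CC#C | intermediate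
25 | chlorobis(cyclopentadienyl)[(1E,4E)-7-(furan-3-yl)-4-methylhepta-1,4-dien-1-yl]zirconium | C/C(=C\CCc1ccoc1)C/C=C/[Zr](Cl)(C1C=CC=C1)C1C=CC=C1 | intermediate
26 | [(1E,4E)-7-(furan-3-yl)-4-methylhepta-1,4-dien-1-yl](methyl)zinc | C/C(=C\CCc1ccoc1)C/C=C/[Zn]C | intermediate
27 | (5S)-5-[(1R,4S,5E,8E)-11-(furan-3-yl)-4-hydroxy-4,8-dimethyl-1-(triethylsilyloxy)undeca-5,8-dien-1-yl]-5-methyloxolan-2-one | C/C(=C\CCc1ccoc1)C/C=C/[C@@](C)(O)CC[C@@H](O[Si](CC)(CC)CC)[C@]1(C)CCC(=O)O1 | intermediate
28 | (5S)-5-[(1R,4S,5E,8E)-11-(furan-3-yl)-1,4-dihydroxy-4,8-dimethylundeca-5,8-dien-1-yl]-5-methyloxolan-2-one | C/C(=C\CCc1ccoc1)C/C=C/[C@@](C)(O)CC[C@@H](O)[C@]1(C)CCC(=O)O1 | target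

Total step count: 15
Longest linear sequence: 9 steps (steps 1–7, 14 and 15); the alkyne arm is steps 8–13.

Steps most likely to fail

Step 14. The process at risk is facial discrimination: the catalyst has to tell a methyl group from a CH2CH2R group, the least differentiated class of ketone for this kind of catalyst, so alkenyl transfer to the Si face could erode the configuration at C4'; methyl transfer from zinc is a second drain. The fallback gives up catalyst control in favour of late separation. It sets out from 12 and 24: the alkenylzinc 26 is generated as before and added to 12 with Ti(OiPr)4 and the racemic ligand, which should give 27 mixed with its C4' epimer, (5S)-5-[(1R,4R,5E,8E)-11-(furan-3-yl)-4-hydroxy-4,8-dimethyl-1-(triethylsilyloxy)undeca-5,8-dien-1-yl]-5-methyloxolan-2-one F1. The mixture is desilylated as in step 15, and the C4' epimer of the target, (5S)-5-[(1R,4R,5E,8E)-11-(furan-3-yl)-1,4-dihydroxy-4,8-dimethylundeca-5,8-dien-1-yl]-5-methyloxolan-2-one F2, is removed by preparative HPLC. The route is rejoined at 28.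

Step 6. The process at risk is capture of the activated epoxide by the C8 ketone oxygen, which would lead to a bridged bicyclic ketal, and acid-induced dehydration of the hemiketal form of the product. The fallback carries C8–C9 through epoxidation and lactonisation as the inert terminal alkene and unveils the ketone afterwards. It sets out from 6: Shi epoxidation under the step 4 conditions, which should touch only the trisubstituted alkene, gives ethyl (4R,5R)-4,5-epoxy-4-methylnon-8-enoate F3. Saponification as in step 5 gives lithium (4R,5R)-4,5-epoxy-4-methylnon-8-enoate F4 and, on acidification, (4R,5R)-4,5-epoxy-4-methylnon-8-enoic acid F5. This is closed with catalytic CSA to (5S)-5-[(1R)-1-hydroxypent-4-en-1-yl]-5-methyloxolan-2-one F6, with no competing carbonyl present. Silylation as in step 7 gives (5S)-5-methyl-5-[(1R)-1-(triethylsilyloxy)pent-4-en-1-yl]oxolan-2-one F7, and a Tsuji–Wacker oxidation run without chloride-derived acid (PdCl2, Cu(OAc)2, O2, DMA/H2O) should then return the route to 12.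

Step 10. The process at risk is oxidative degradation of the electron-rich furan and over-oxidation, leaving low conversion to the allylic alcohol. The fallback builds the oxygenated (E)-alkene by C–C bond formation instead of C–H oxidation. It sets out from 14: the Grignard reagent 16 is made as in step 9 and added with CuI (10 mol%) to 2-methyl-2-vinyloxirane in THF at −30 °C. Anti-SN2' opening of the vinyl epoxide should give 19 directly, predominantly as the (E)-isomer; any (Z)-isomer would be removed on AgNO3-impregnated silica. The route is rejoined at 19, and this detour makes no compound outside the list (entry F0).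

Further compounds
F1 | step 14 | (5S)-5-[(1R,4R,5E,8E)-11-(furan-3-yl)-4-hydroxy-4,8-dimethyl-1-(triethylsilyloxy)undeca-5,8-dien-1-yl]-5-methyloxolan-2-one | C/C(=C\CCc1ccoc1)C/C=C/[C@](C)(O)CC[C@@H](O[Si](CC)(CC)CC)[C@]1(C)CCC(=O)O1
F2 | step 14 | (5S)-5-[(1R,4R,5E,8E)-11-(furan-3-yl)-1,4-dihydroxy-4,8-dimethylundeca-5,8-dien-1-yl]-5-methyloxolan-2-one | C/C(=C\CCc1ccoc1)C/C=C/[C@](C)(O)CC[C@@H](O)[C@]1(C)CCC(=O)O1
F3 | step 6 | ethyl (4R,5R)-4,5-epoxy-4-methylnon-8-enoate | C=CCC[C@H]1O[C@]1(C)CCC(=O)OCC
F4 | step 6 | lithium (4R,5R)-4,5-epoxy-4-methylnon-8-enoate | [Li+].C=CCC[C@H]1O[C@]1(C)CCC(=O)[O-]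
F5 | step 6 | (4R,5R)-4,5-epoxy-4-methylnon-8-enoic acid | C=CCC[C@H]1O[C@]1(C)CCC(=O)O
F6 | step 6 | (5S)-5-[(1R)-1-hydroxypent-4-en-1-yl]-5-methyloxolan-2-one | C=CCC[C@@H](O)[C@]1(C)CCC(=O)O1
F7 | step 6 | (5S)-5-methyl-5-[(1R)-1-(triethylsilyloxy)pent-4-en-1-yl]oxolan-2-one | C=CCC[C@@H](O[Si](CC)(CC)CC)[C@]1(C)CCC(=O)O1
F0 | step 10 | none | none
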